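## Retrosynthetic overview

1. Rings are built in the order C → B → A; the two prenyl groups go on last, one after the other, by C‑alkylation at C‑5 of the acyl‑trione 27.
2. Ring A is closed by a Dieckmann‑type attack of a triketone side chain (on the equatorial acyl carbon) onto a γ‑lactone carbonyl (the axial one), which also frees the C‑7′ tertiary alcohol.
3. The spiro centre and the C‑7′ carbinol are set together by iodolactonisation of a gem‑diacid on a rigid trans‑hydrindane, where only the axial CO2H can reach the exocyclic alkene.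
4. Ring B comes from an intramolecular malonate alkylation by an allylic chloride; the ring C stereocentres come from (R)‑4‑silyloxycyclopentenone by anti conjugate addition, α‑aminomethylation/malonate Michael addition and methyl addition, with the auxiliary oxygen removed by Barton–McCombie deoxygenation.
5. Absolute configuration comes from a lipase desymmetrisation of meso cis‑cyclopent‑4‑ene‑1,3‑diol.

Assumption: ring A of the target is drawn as one enol tautomer of a rapidly equilibrating acyl‑trione; all tautomers (including the triketo drawing of 25 and the dienol drawing of 29) count as the same compound.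

Locants used below: hydrindane atoms are C‑1′ to C‑7a′ (spiro atom C‑5′ = C‑1 of ring A); ring A is C‑1 to C‑6 as in the name of 30. Ring C is the cyclopentane and ring B the cyclohexane of the hydrindane.

## Route

Step 1
Reactants: 1 cis‑cyclopent‑4‑ene‑1,3‑diol (meso)
Product: 2 (1S,4R)‑4‑hydroxycyclopent‑2‑en‑1‑yl acetate
Conditions: porcine pancreatic lipase (pancreatin), vinyl acetate, Et3N (cat), THF, rt
Reagents that add atoms: vinyl acetate, CC(=O)OC=C
Why: Lipase‑catalysed enantiotopic‑group‑selective transesterification (desymmetrisation of a meso diol) acylates only one of the two mirror‑related carbinols, so this catalytic asymmetric step fixes both stereocentres of 2 in high ee, and the vinyl ester makes the acylation irreversible.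

Step 2
Reactants: 2 (1S,4R)‑4‑hydroxycyclopent‑2‑en‑1‑yl acetate
Product: 3 (1S,4R)‑4‑[(tert‑butyldimethylsilyl)oxy]cyclopent‑2‑en‑1‑yl acetate
Conditions: TBSCl, imidazole, DMF, rt
Reagents that add atoms: tert‑butyldimethylsilyl chloride, CC(C)(C)[Si](C)(C)Cl
Why: Silylation of the free secondary alcohol (Corey conditions) differentiates the two oxygens permanently without touching either stereocentre.

Step 3
Reactants: 3 (1S,4R)‑4‑[(tert‑butyldimethylsilyl)oxy]cyclopent‑2‑en‑1‑yl acetate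
Product: 4 (1S,4R)‑4‑[(tert‑butyldimethylsilyl)oxy]cyclopent‑2‑en‑1‑ol
Conditions: K2CO3 (cat), MeOH, 0 °C → rt
Reagents that add atoms: none
Why: Base‑catalysed transesterification (methanolysis) removes the acetate while the silyl ether and both allylic stereocentres survive.

Step 4
Reactants: 4 (1S,4R)‑4‑[(tert‑butyldimethylsilyl)oxy]cyclopent‑2‑en‑1‑ol
Product: 5 (R)‑4‑[(tert‑butyldimethylsilyl)oxy]cyclopent‑2‑en‑1‑one
Conditions: Dess–Martin periodinane, CH2Cl2, 0 °C → rt
Reagents that add atoms: none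
Why: Dess–Martin oxidation of the allylic alcohol gives the enone under non‑basic conditions, so the remaining silyloxy stereocentre neither racemises nor eliminates.

Step 5
Reactants: 5 (R)‑4‑[(tert‑butyldimethylsilyl)oxy]cyclopent‑2‑en‑1‑one; 6 isopropenylmagnesium bromide
Product: 7 (3S,4R)‑4‑[(tert‑butyldimethylsilyl)oxy]‑3‑(prop‑1‑en‑2‑yl)‑1‑[(trimethylsilyl)oxy]cyclopent‑1‑ene (3,4‑trans)
Conditions: CuBr·SMe2 (10 mol %), TMSCl, THF, −78 °C; Et3N, pentane work‑up
Reagents that add atoms: chlorotrimethylsilane, C[Si](C)(C)Cl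
Why: Copper‑catalysed conjugate addition of the Grignard reagent with in‑situ silyl trapping delivers the isopropenyl group anti to the C‑4 silyloxy group (as in prostaglandin three‑component couplings), which sets C‑7a′, and TMSCl fixes the enolate regiochemistry before it can expel the silyloxy group.

Step 6
Reactants: 7 (3S,4R)‑4‑[(tert‑butyldimethylsilyl)oxy]‑3‑(prop‑1‑en‑2‑yl)‑1‑[(trimethylsilyl)oxy]cyclopent‑1‑ene
Product: 8 (2S,3S,4R)‑4‑[(tert‑butyldimethylsilyl)oxy]‑2‑[(dimethylamino)methyl]‑3‑(prop‑1‑en‑2‑yl)cyclopentan‑1‑one (2,3‑trans, 3,4‑trans)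
Conditions: CH2=NMe2+ I− (Eschenmoser's salt), CH2Cl2, rt; NaHCO3 (aq) work‑up
Reagents that add atoms: N,N‑dimethylmethyleneiminium iodide, C=[N+](C)C.[I-]
Why: Mannich‑type aminomethylation of the silyl enol ether puts the one‑carbon unit C‑4′ on the enol carbon anti to the neighbouring isopropenyl group, giving the 2,3‑trans ketone.

Step 7
Reactants: 8 (2S,3S,4R)‑4‑[(tert‑butyldimethylsilyl)oxy]‑2‑[(dimethylamino)methyl]‑3‑(prop‑1‑en‑2‑yl)cyclopentan‑1‑one
Product: 9 {[(1S,2S,3R)‑3‑[(tert‑butyldimethylsilyl)oxy]‑5‑oxo‑2‑(prop‑1‑en‑2‑yl)cyclopentyl]methyl}trimethylammonium iodide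
Conditions: MeI (excess), MeCN, rt; evaporate
Reagents that add atoms: iodomethane, CI
Why: Menshutkin quaternisation turns the amine into a leaving group under neutral conditions that do not disturb the β‑silyloxy ketone.

Step 8
Reactants: 9 trimethylammonium iodide of 8; 10 dimethyl malonate
Product: 12 dimethyl 2‑{[(1R,2S,3R)‑3‑[(tert‑butyldimethylsilyl)oxy]‑5‑oxo‑2‑(prop‑1‑en‑2‑yl)cyclopentyl]methyl}propanedioate, via exo‑methylene ketone 11 (not isolated)
Conditions: NaH (1.1 equiv), dimethyl malonate (1.3 equiv), THF, 0 °C; then 9, 0 °C → rt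
Reagents that add atoms: none
Why: E1cB loss of trimethylamine gives the α‑methylene ketone, which the malonate anion captures at once (Michael addition, the Stork–Isobe tactic), and protonation of the enolate under equilibrating conditions leaves the new arm at C‑3a′ trans to the isopropenyl group.

Step 9
Reactants: 12 dimethyl 2‑{[(1R,2S,3R)‑3‑[(tert‑butyldimethylsilyl)oxy]‑5‑oxo‑2‑(prop‑1‑en‑2‑yl)cyclopentyl]methyl}propanedioate
Product: 13 dimethyl 2‑{[(1R,2S,4R,5S)‑4‑[(tert‑butyldimethylsilyl)oxy]‑2‑hydroxy‑2‑methyl‑5‑(prop‑1‑en‑2‑yl)cyclopentyl]methyl}propanedioate (OH cis to the malonylmethyl arm and to OTBS)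
Conditions: CeCl3 (anhydrous), MeMgBr, THF, −78 °C; AcOH quench at −78 °C
Reagents that add atoms: methylmagnesium bromide, C[Mg]Br
Why: Organocerium 1,2‑addition (Imamoto conditions) tolerates the esters and the enolisable β‑silyloxy ketone, and the methyl group should enter anti to both the adjacent malonylmethyl arm and the C‑1′ silyloxy group (the face taken by bulky reagents on 11‑silyloxy prostaglandin E ketones), so the new C‑3′ hydroxyl is cis to that arm.

Step 10
Reactants: 13 dimethyl 2‑{[(1R,2S,4R,5S)‑4‑[(tert‑butyldimethylsilyl)oxy]‑2‑hydroxy‑2‑methyl‑5‑(prop‑1‑en‑2‑yl)cyclopentyl]methyl}propanedioate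
Product: 14 dimethyl 2‑{[(1R,2S,4R,5S)‑4‑[(tert‑butyldimethylsilyl)oxy]‑5‑(3‑chloroprop‑1‑en‑2‑yl)‑2‑hydroxy‑2‑methylcyclopentyl]methyl}propanedioate
Conditions: Ca(OCl)2, CO2 (solid), CH2Cl2/H2O, 0 °C
Reagents that add atoms: calcium hypochlorite, [Ca+2].[O-]Cl.[O-]Cl
Why: Ene‑type allylic chlorination by HOCl (Wolinsky conditions) converts the isopropenyl group into a 2‑substituted allyl chloride with transposition of the double bond and without involving any stereocentre.

Step 11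
Reactants: 14 dimethyl 2‑{[(1R,2S,4R,5S)‑4‑[(tert‑butyldimethylsilyl)oxy]‑5‑(3‑chloroprop‑1‑en‑2‑yl)‑2‑hydroxy‑2‑methylcyclopentyl]methyl}propanedioate
Product: 15 dimethyl (1R,3S,3aR,7aS)‑1‑[(tert‑butyldimethylsilyl)oxy]‑3‑hydroxy‑3‑methyl‑7‑methylideneoctahydro‑5H‑indene‑5,5‑dicarboxylate (trans‑fused)
Conditions: Cs2CO3, MeCN, rt → 45 °C
Reagents that add atoms: none
Why: Intramolecular malonate alkylation (6‑exo‑tet SN2 on the allylic chloride) closes ring B, and because the two arms are trans on the cyclopentane the hydrindane is necessarily trans‑fused.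

Step 12
Reactants: 15 dimethyl (1R,3S,3aR,7aS)‑1‑[(tert‑butyldimethylsilyl)oxy]‑3‑hydroxy‑3‑methyl‑7‑methylideneoctahydro‑5H‑indene‑5,5‑dicarboxylate
Product: 16 dimethyl (1R,3S,3aR,7aS)‑1,3‑dihydroxy‑3‑methyl‑7‑methylideneoctahydro‑5H‑indene‑5,5‑dicarboxylate
Conditions: HF·pyridine, THF/pyridine, 0 °C → rt
Reagents that add atoms: none
Why: Fluoride‑mediated desilylation frees the secondary C‑1′ alcohol once its stereodirecting role is over.

Step 13
Reactants: 16 dimethyl (1R,3S,3aR,7aS)‑1,3‑dihydroxy‑3‑methyl‑7‑methylideneoctahydro‑5H‑indene‑5,5‑dicarboxylate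
Product: 17 dimethyl (1R,3S,3aR,7aS)‑3‑hydroxy‑3‑methyl‑7‑methylidene‑1‑[(phenoxycarbonothioyl)oxy]octahydro‑5H‑indene‑5,5‑dicarboxylate
Conditions: PhOC(S)Cl, pyridine, DMAP (cat), CH2Cl2, 0 °C
Reagents that add atoms: O‑phenyl chlorothionoformate, S=C(Cl)Oc1ccccc1
Why: Thioacylation is selective for the secondary hydroxyl because the tertiary C‑3′ alcohol is too hindered to react.

Step 14
Reactants: 17 dimethyl (1R,3S,3aR,7aS)‑3‑hydroxy‑3‑methyl‑7‑methylidene‑1‑[(phenoxycarbonothioyl)oxy]octahydro‑5H‑indene‑5,5‑dicarboxylate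
Product: 18 dimethyl (3S,3aR,7aS)‑3‑hydroxy‑3‑methyl‑7‑methylideneoctahydro‑5H‑indene‑5,5‑dicarboxylate
Conditions: Bu3SnH, AIBN (cat), toluene, 90 °C
Reagents that add atoms: none
Why: Barton–McCombie radical deoxygenation removes the auxiliary C‑1′ oxygen, the secondary radical being reduced by the stannane faster than it can interact with the exocyclic alkene.

Step 15
Reactants: 18 dimethyl (3S,3aR,7aS)‑3‑hydroxy‑3‑methyl‑7‑methylideneoctahydro‑5H‑indene‑5,5‑dicarboxylate
Product: 19 (3S,3aR,7aS)‑3‑hydroxy‑3‑methyl‑7‑methylideneoctahydro‑5H‑indene‑5,5‑dicarboxylic acid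
Conditions: KOH, MeOH/H2O, 65 °C; HCl (aq) to pH 2 at 0 °C
Reagents that add atoms: potassium hydroxide, [K+].[OH-]
Why: Saponification of both esters gives the gem‑diacid, which does not decarboxylate at this temperature and whose C‑5′ is not yet stereogenic.

Step 16
Reactants: 19 (3S,3aR,7aS)‑3‑hydroxy‑3‑methyl‑7‑methylideneoctahydro‑5H‑indene‑5,5‑dicarboxylic acid
Product: 20 (3S,3aR,5R,7R,7aS)‑3‑hydroxy‑7‑(iodomethyl)‑3‑methyloctahydroindene‑5,5‑dicarboxylic acid 5,7‑lactone (γ‑lactone from the axial carboxyl onto O‑7; equatorial CO2H free)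
Conditions: I2, NaHCO3, MeCN/H2O, 0 °C, dark
Reagents that add atoms: iodine, II
Why: In this iodolactonisation (5‑exo, Markovnikov) only the carboxylate that is axial on the rigid trans‑hydrindane chair can reach C‑7′, so it alone lactonises and delivers oxygen to the axial face of C‑7′, which fixes the future spiro centre C‑5′ and the C‑7′ carbinol together in the required relative configuration.

Step 17
Reactants: 20 iodolactone acid
Product: 21 (3S,3aR,5R,7R,7aS)‑3‑hydroxy‑3,7‑dimethyloctahydroindene‑5,5‑dicarboxylic acid 5,7‑lactone (equatorial CO2H free)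
Conditions: Bu3SnH, AIBN (cat), benzene, 80 °C
Reagents that add atoms: none
Why: Radical dehalogenation turns the iodomethyl group into the C‑7′ methyl group without touching the lactone or any stereocentre.

Step 18
Reactants: 21 lactone acid
Product: 23 3‑O‑TBS ether of the 5‑carbonyl chloride of 21, via bis‑silyl derivative 22 (not isolated)
Conditions: TBSOTf (2.5 equiv), 2,6‑lutidine, CH2Cl2, 0 °C → rt; then (COCl)2, DMF (cat), CH2Cl2, 0 °C → rt
Reagents that add atoms: tert‑butyldimethylsilyl triflate, CC(C)(C)[Si](C)(C)OS(=O)(=O)C(F)(F)F; oxalyl chloride, ClC(=O)C(Cl)=O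
Why: Silylation protects the C‑3′ alcohol and makes the silyl ester, which oxalyl chloride/DMF converts into the acid chloride under neutral conditions (Wissner–Grudzinskas procedure) that spare the silyl ether and the lactone.

Step 19
Reactants: 23 lactone acid chloride; 24 5‑methylhexane‑2,4‑dione
Product: 25 3‑O‑TBS lactone bearing an equatorial 2‑acetyl‑4‑methyl‑3‑oxopentanoyl group at C‑5′ (triketone, enolised)
Conditions: MgCl2, pyridine, CH2Cl2, 0 °C → rt; HCl (aq) work‑up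
Reagents that add atoms: none
Why: Soft‑enolisation C‑acylation of the magnesium diketonate (Rathke conditions) bonds the carbon that carries the acetyl and isobutyryl groups (future C‑3) to the equatorial acyl carbon (future C‑2), so the acyl side of ring A is tied to the equatorial carbonyl by connectivity.

Step 20
Reactants: 25 triketone lactone
Product: 27 (1S,3′S,3a′R,7′R,7a′S)‑3′,4,7′‑trihydroxy‑3′,7′‑dimethyl‑3‑(2‑methylpropanoyl)octahydrospiro[cyclohex‑3‑ene‑1,5′‑indene]‑2,6‑dione, via silyl ether 26 (not isolated)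
Conditions: LiN(iPr)2 (3.5 equiv), THF, −78 → 0 °C; HCl (aq) quench; then HF (aq, 48%), MeCN, rt
Reagents that add atoms: none
Why: In this Dieckmann‑type intramolecular Claisen condensation the dianion formed at the acetyl methyl group attacks the lactone carbonyl in a six‑membered closure, expels the C‑7′ alkoxide and ends as the stabilised acyl‑trione enolate, so the spiro configuration from step 16 is carried over unchanged, and aqueous HF then removes the tertiary silyl ether.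

Step 21
Reactants: 27 bis‑desprenyl acyl‑trione; 28 prenyl bromide (1‑bromo‑3‑methylbut‑2‑ene)
Product: 29 (1S,3′S,3a′R,7′R,7a′S)‑3′,4,6,7′‑tetrahydroxy‑3′,7′‑dimethyl‑5‑(3‑methylbut‑2‑en‑1‑yl)‑3‑(2‑methylpropanoyl)octahydrospiro[cyclohexa‑3,5‑diene‑1,5′‑inden]‑2‑one (5‑mono‑prenyl acyl‑trione, drawn as its 4,6‑dienol)
Conditions: NaOMe (2.0 equiv), MeOH, −20 → 0 °C; prenyl bromide (1.0 equiv, slow addition); HCl (aq) work‑up; recovered 27 recycled
Reagents that add atoms: none
Why: C‑alkylation of the acyl‑trione dianion at its only CH2 position C‑5 (cyclohexane‑1,3‑dione‑type alkylation, as in the lupulone series) is held at the mono‑prenyl stage by using one equivalent of halide, the product re‑enolises so C‑5 is not a stereocentre, and any over‑alkylated material is already 30.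

Step 22
Reactants: 29 5‑mono‑prenyl acyl‑trione; 28 prenyl bromide (1‑bromo‑3‑methylbut‑2‑ene)
Product: 30 (1S,3′S,3a′R,7′R,7a′S)‑3′,4,7′‑trihydroxy‑3′,7′‑dimethyl‑5,5‑bis(3‑methylbut‑2‑en‑1‑yl)‑3‑(2‑methylpropanoyl)octahydrospiro[cyclohex‑3‑ene‑1,5′‑indene]‑2,6‑dione (target CNP0273836.6)
Conditions: NaOMe (2.2 equiv), prenyl bromide (1.3 equiv), MeOH, 0 °C → rt; HCl (aq) work‑up
Reagents that add atoms: none
Why: A second C‑alkylation of the dianion at the now tertiary C‑5 (the lupulone‑type alkylation of a deoxyhumulone) builds the geminal prenyl pair, creates no stereocentre because the two groups are identical, and leaves the tertiary alcohols untouched in the protic medium that favours C‑ over O‑alkylation.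

## Compound list

1 | cis‑cyclopent‑4‑ene‑1,3‑diol (meso) | O[C@@H]1C=C[C@H](O)C1 | starting material
2 | (1S,4R)‑4‑hydroxycyclopent‑2‑en‑1‑yl acetate | CC(=O)O[C@@H]1C=C[C@H](O)C1 | intermediate
3 | (1S,4R)‑4‑[(tert‑butyldimethylsilyl)oxy]cyclopent‑2‑en‑1‑yl acetate | CC(=O)O[C@@H]1C=C[C@H](O[Si](C)(C)C(C)(C)C)C1 | intermediate
4 | (1S,4R)‑4‑[(tert‑butyldimethylsilyl)oxy]cyclopent‑2‑en‑1‑ol | O[C@@H]1C=C[C@H](O[Si](C)(C)C(C)(C)C)C1 | intermediate
5 | (R)‑4‑[(tert‑butyldimethylsilyl)oxy]cyclopent‑2‑en‑1‑one | O=C1C=C[C@H](O[Si](C)(C)C(C)(C)C)C1 | intermediate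
6 | isopropenylmagnesium bromide | CC(=C)[Mg]Br | starting material
7 | (3S,4R)‑4‑[(tert‑butyldimethylsilyl)oxy]‑3‑(prop‑1‑en‑2‑yl)‑1‑[(trimethylsilyl)oxy]cyclopent‑1‑ene | C[Si](C)(C)OC1=C[C@@H](C(C)=C)[C@H](O[Si](C)(C)C(C)(C)C)C1 | intermediate
8 | (2S,3S,4R)‑4‑[(tert‑butyldimethylsilyl)oxy]‑2‑[(dimethylamino)methyl]‑3‑(prop‑1‑en‑2‑yl)cyclopentan‑1‑one | CN(C)C[C@@H]1[C@@H](C(C)=C)[C@H](O[Si](C)(C)C(C)(C)C)CC1=O | intermediate
9 | {[(1S,2S,3R)‑3‑[(tert‑butyldimethylsilyl)oxy]‑5‑oxo‑2‑(prop‑1‑en‑2‑yl)cyclopentyl]methyl}trimethylammonium iodide | C[N+](C)(C)C[C@@H]1[C@@H](C(C)=C)[C@H](O[Si](C)(C)C(C)(C)C)CC1=O.[I-] | intermediate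
10 | dimethyl malonate | COC(=O)CC(=O)OC | starting material
11 | (3R,4R)‑4‑[(tert‑butyldimethylsilyl)oxy]‑2‑methylidene‑3‑(prop‑1‑en‑2‑yl)cyclopentan‑1‑one | C=C1[C@@H](C(C)=C)[C@H](O[Si](C)(C)C(C)(C)C)CC1=O | intermediate
12 | dimethyl 2‑{[(1R,2S,3R)‑3‑[(tert‑butyldimethylsilyl)oxy]‑5‑oxo‑2‑(prop‑1‑en‑2‑yl)cyclopentyl]methyl}propanedioate | COC(=O)C(C(=O)OC)C[C@@H]1[C@@H](C(C)=C)[C@H](O[Si](C)(C)C(C)(C)C)CC1=O | intermediate
13 | dimethyl 2‑{[(1R,2S,4R,5S)‑4‑[(tert‑butyldimethylsilyl)oxy]‑2‑hydroxy‑2‑methyl‑5‑(prop‑1‑en‑2‑yl)cyclopentyl]methyl}propanedioate | COC(=O)C(C(=O)OC)C[C@@H]1[C@@H](C(C)=C)[C@H](O[Si](C)(C)C(C)(C)C)C[C@]1(C)O | intermediate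
14 | dimethyl 2‑{[(1R,2S,4R,5S)‑4‑[(tert‑butyldimethylsilyl)oxy]‑5‑(3‑chloroprop‑1‑en‑2‑yl)‑2‑hydroxy‑2‑methylcyclopentyl]methyl}propanedioate | COC(=O)C(C(=O)OC)C[C@@H]1[C@@H](C(=C)CCl)[C@H](O[Si](C)(C)C(C)(C)C)C[C@]1(C)O | intermediate
15 | dimethyl (1R,3S,3aR,7aS)‑1‑[(tert‑butyldimethylsilyl)oxy]‑3‑hydroxy‑3‑methyl‑7‑methylideneoctahydro‑5H‑indene‑5,5‑dicarboxylate | COC(=O)C1(C(=O)OC)C[C@@H]2[C@H]([C@H](O[Si](C)(C)C(C)(C)C)C[C@]2(C)O)C(=C)C1 | intermediate
16 | dimethyl (1R,3S,3aR,7aS)‑1,3‑dihydroxy‑3‑methyl‑7‑methylideneoctahydro‑5H‑indene‑5,5‑dicarboxylate | COC(=O)C1(C(=O)OC)C[C@@H]2[C@H]([C@H](O)C[C@]2(C)O)C(=C)C1 | intermediate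
17 | dimethyl (1R,3S,3aR,7aS)‑3‑hydroxy‑3‑methyl‑7‑methylidene‑1‑[(phenoxycarbonothioyl)oxy]octahydro‑5H‑indene‑5,5‑dicarboxylate | COC(=O)C1(C(=O)OC)C[C@@H]2[C@H]([C@H](OC(=S)Oc3ccccc3)C[C@]2(C)O)C(=C)C1 | intermediate
18 | dimethyl (3S,3aR,7aS)‑3‑hydroxy‑3‑methyl‑7‑methylideneoctahydro‑5H‑indene‑5,5‑dicarboxylate | COC(=O)C1(C(=O)OC)C[C@@H]2[C@H](CC[C@]2(C)O)C(=C)C1 | intermediate
19 | (3S,3aR,7aS)‑3‑hydroxy‑3‑methyl‑7‑methylideneoctahydro‑5H‑indene‑5,5‑dicarboxylic acid | OC(=O)C1(C(=O)O)C[C@@H]2[C@H](CC[C@]2(C)O)C(=C)C1 | intermediate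
20 | (3S,3aR,5R,7R,7aS)‑3‑hydroxy‑7‑(iodomethyl)‑3‑methyloctahydroindene‑5,5‑dicarboxylic acid 5,7‑lactone | OC(=O)[C@]12C[C@@H]3[C@H](CC[C@]3(C)O)[C@](CI)(OC1=O)C2 | intermediate
21 | (3S,3aR,5R,7R,7aS)‑3‑hydroxy‑3,7‑dimethyloctahydroindene‑5,5‑dicarboxylic acid 5,7‑lactone | OC(=O)[C@]12C[C@@H]3[C@H](CC[C@]3(C)O)[C@](C)(OC1=O)C2 | intermediate
22 | 3‑O‑TBS ether TBS ester of 21 | CC(C)(C)[Si](C)(C)OC(=O)[C@]12C[C@@H]3[C@H](CC[C@]3(C)O[Si](C)(C)C(C)(C)C)[C@](C)(OC1=O)C2 | intermediate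
23 | 3‑O‑TBS ether of the 5‑carbonyl chloride of 21 | ClC(=O)[C@]12C[C@@H]3[C@H](CC[C@]3(C)O[Si](C)(C)C(C)(C)C)[C@](C)(OC1=O)C2 | intermediate
24 | 5‑methylhexane‑2,4‑dione | CC(=O)CC(=O)C(C)C | starting material
25 | 3‑O‑TBS lactone with equatorial 2‑acetyl‑4‑methyl‑3‑oxopentanoyl group at C‑5′ (triketo drawing) | CC(=O)C(C(=O)C(C)C)C(=O)[C@]12C[C@@H]3[C@H](CC[C@]3(C)O[Si](C)(C)C(C)(C)C)[C@](C)(OC1=O)C2 | intermediate
26 | 3′‑O‑TBS ether of 27 | C1C(=O)[C@@]2(C[C@@H]3[C@H](CC[C@]3(C)O[Si](C)(C)C(C)(C)C)[C@](C)(O)C2)C(=O)C(C(=O)C(C)C)=C1O | intermediate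
27 | (1S,3′S,3a′R,7′R,7a′S)‑3′,4,7′‑trihydroxy‑3′,7′‑dimethyl‑3‑(2‑methylpropanoyl)octahydrospiro[cyclohex‑3‑ene‑1,5′‑indene]‑2,6‑dione | C1C(=O)[C@@]2(C[C@@H]3[C@H](CC[C@]3(C)O)[C@](C)(O)C2)C(=O)C(C(=O)C(C)C)=C1O | intermediate
28 | prenyl bromide (1‑bromo‑3‑methylbut‑2‑ene) | CC(C)=CCBr | starting material
29 | (1S,3′S,3a′R,7′R,7a′S)‑3′,4,6,7′‑tetrahydroxy‑3′,7′‑dimethyl‑5‑(3‑methylbut‑2‑en‑1‑yl)‑3‑(2‑methylpropanoyl)octahydrospiro[cyclohexa‑3,5‑diene‑1,5′‑inden]‑2‑one (5‑mono‑prenyl acyl‑trione, dienol drawing) | CC(C)=CCC1=C(O)[C@@]2(C[C@@H]3[C@H](CC[C@]3(C)O)[C@](C)(O)C2)C(=O)C(C(=O)C(C)C)=C1O | intermediate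
30 | (1S,3′S,3a′R,7′R,7a′S)‑3′,4,7′‑trihydroxy‑3′,7′‑dimethyl‑5,5‑bis(3‑methylbut‑2‑en‑1‑yl)‑3‑(2‑methylpropanoyl)octahydrospiro[cyclohex‑3‑ene‑1,5′‑indene]‑2,6‑dione | CC(C)=CCC1(CC=C(C)C)C(=O)[C@@]2(C[C@@H]3[C@H](CC[C@]3(C)O)[C@](C)(O)C2)C(=O)C(C(=O)C(C)C)=C1O | target

## Totals and risks

Total step count: 22. Longest linear sequence: 22 steps (1 → 30; fully linear, with 6, 10, 24 and 28 added as reagent‑like building blocks).

**Risk 1, step 20 (ring A closure onto the hindered lactone).** The triacylmethane may fragment or enolise at the wrong site before the dianion reaches the neopentyl‑type lactone carbonyl. The fallback sets out from 21 and comes back at 27, forming the C‑5/C‑6 bond first and the C‑2/C‑3 bond second. Compound 21 is converted into its lithium carboxylate (LiN(iPr)2, 1 equiv) and treated with the dilithio dianion of 24 (LiN(iPr)2, 2 equiv, THF, −78 → 0 °C). The terminal carbanion opens the lactone at its carbonyl while the carboxylate is inert, giving (3S,3aR,5S,7R,7aS)‑3,7‑dihydroxy‑3,7‑dimethyl‑5‑(6‑methyl‑3,5‑dioxoheptanoyl)octahydroindene‑5‑carboxylic acid F1, with the chain axial and the CO2H equatorial. DCC and DMAP in CH2Cl2 then activate the equatorial acid, which O‑acylates the diketone enol and is relayed by DMAP to carbon, closing ring A to 27. Because the chain is bonded to the former lactone carbon and the acyl‑bearing carbon to the former free acid, the spiro configuration is the same as in the main route.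

**Risk 2, step 22 (second prenylation, which builds the quaternary C‑5).** O‑alkylation at the hindered, fully substituted position and retro‑Claisen cleavage of the C‑6 ketone can lower the yield. The fallback sets out from 27, replaces both prenylations and comes back at 30. Compound 27 is allylated twice at C‑5 with allyl methyl carbonate and Pd(PPh3)4 (5 mol %) in THF at rt; under this Tsuji–Trost chemistry O‑allyl products re‑ionise and funnel to carbon. The product is the 5,5‑diallyl analogue of 30, (1S,3′S,3a′R,7′R,7a′S)‑3′,4,7′‑trihydroxy‑3′,7′‑dimethyl‑3‑(2‑methylpropanoyl)‑5,5‑di(prop‑2‑en‑1‑yl)octahydrospiro[cyclohex‑3‑ene‑1,5′‑indene]‑2,6‑dione F2. Cross‑metathesis of both allyl groups with 2‑methylbut‑2‑ene (second‑generation Grubbs catalyst, CH2Cl2, 40 °C) then gives 30.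

**Risk 3, step 10 (HOCl ene chlorination).** HOCl may abstract the ring methine hydrogen instead of a methyl hydrogen, add across the alkene, or chlorinate the malonate. The fallback sets out from 13 and comes back at 15, replacing the chloride/SN2 pair by an allylic oxidation and a palladium π‑allyl cyclisation. Allylic oxidation of 13 (SeO2 cat, t‑BuOOH, CH2Cl2, rt) gives dimethyl 2‑{[(1R,2S,4R,5S)‑4‑[(tert‑butyldimethylsilyl)oxy]‑2‑hydroxy‑5‑(3‑hydroxyprop‑1‑en‑2‑yl)‑2‑methylcyclopentyl]methyl}propanedioate F3. Methyl chloroformate and pyridine (CH2Cl2, 0 °C) acylate only the primary allylic hydroxyl to give the allyl methyl carbonate of F3 F4. Pd(PPh3)4 (5 mol %) in THF (rt → 50 °C) then ionises the carbonate, and the liberated methoxide deprotonates the malonate, which attacks either terminus of the symmetrical 2‑substituted π‑allyl unit to give 15.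

## Further compounds

F1 | step 20 | (3S,3aR,5S,7R,7aS)‑3,7‑dihydroxy‑3,7‑dimethyl‑5‑(6‑methyl‑3,5‑dioxoheptanoyl)octahydroindene‑5‑carboxylic acid | CC(C)C(=O)CC(=O)CC(=O)[C@]1(C(=O)O)C[C@@H]2[C@H](CC[C@]2(C)O)[C@](C)(O)C1
F2 | step 22 | 5,5‑diallyl analogue of 30 | C=CCC1(CC=C)C(=O)[C@@]2(C[C@@H]3[C@H](CC[C@]3(C)O)[C@](C)(O)C2)C(=O)C(C(=O)C(C)C)=C1O
F3 | step 10 | dimethyl 2‑{[(1R,2S,4R,5S)‑4‑[(tert‑butyldimethylsilyl)oxy]‑2‑hydroxy‑5‑(3‑hydroxyprop‑1‑en‑2‑yl)‑2‑methylcyclopentyl]methyl}propanedioate | COC(=O)C(C(=O)OC)C[C@@H]1[C@@H](C(=C)CO)[C@H](O[Si](C)(C)C(C)(C)C)C[C@]1(C)O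
F4 | step 10 | allyl methyl carbonate of F3 | COC(=O)C(C(=O)OC)C[C@@H]1[C@@H](C(=C)COC(=O)OC)[C@H](O[Si](C)(C)C(C)(C)C)C[C@]1(C)O
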